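**Strategy.** The route rests on opening the oxepane of the trans-fused perhydro-1-benzoxepine across C5–C5a and O1–C2. In one flask a primary radical from an enantiopure bromo epoxide adds to the β-carbon (future quaternary C5a) of a 4-silyloxycyclohexenone β-keto ester, anti to the oxygen on C9a, and acid then lets that oxygen open the epoxide at its tertiary carbon. The step exploits the vicinal O1/C5a pair on the cyclohexane ring and the C2(Me)2–C3(OH) unit of the oxepane, which is an opened trisubstituted epoxide. The β-keto ester then receives the hydroazulene half as an allyl unit, and methyl addition to the ring ketone finishes the target.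

Key step: step 9

Remark: centres that are enolisable or destroyed later (ester-bearing carbons of 11, 12, 21 and 26, the two new centres of 17, the carbinol carbon of 25) are left undefined; the oxazaborolidinium antipode in step 10 is taken to be the one that gives the R adduct.

**Right-hand fragment**

Step 1
Reactants: 1 4-methoxy-2-methylphenol
Product: 2 4,4-dimethoxy-2-methylcyclohexa-2,5-dien-1-one
Conditions: PhI(OAc)2, MeOH, 0 °C
Reagents that add atoms: methanol (CO)
Why: Oxidative dearomatization of the para-methoxyphenol; the phenoxonium ion is trapped by methanol at C4 to give the quinone monoketal.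

Step 2
Reactants: 2 4,4-dimethoxy-2-methylcyclohexa-2,5-dien-1-one
Product: 3 4,4-dimethoxy-2-methylcyclohex-2-en-1-one
Conditions: H2 (1 atm), RhCl(PPh3)3 (cat.), PhH, rt
Reagents that add atoms: none
Why: Chemoselective homogeneous hydrogenation; the catalyst should reduce only the unhindered disubstituted C5=C6 bond and leave the methyl-bearing trisubstituted alkene.

Step 3
Reactants: 3 4,4-dimethoxy-2-methylcyclohex-2-en-1-one
Product: 4 (1R)-4,4-dimethoxy-2-methylcyclohex-2-en-1-ol
Conditions: (S)-Me-CBS oxazaborolidine (cat.), BH3·SMe2, THF, −30 °C; MeOH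
Reagents that add atoms: none
Why: Corey–Bakshi–Shibata reduction; the α-methylvinyl group is the large substituent, so the (S)-catalyst should give the R allylic alcohol.

Step 4
Reactants: 4 (1R)-4,4-dimethoxy-2-methylcyclohex-2-en-1-ol
Product: 5 (4R)-4-hydroxy-3-methylcyclohex-2-en-1-one
Conditions: (CO2H)2, acetone–H2O, rt
Reagents that add atoms: water (O)
Why: Mild hydrolysis of the dimethyl ketal unveils the ketone in conjugation with the ring alkene (a transposed γ-hydroxy enone); the carbinol centre is untouched.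

Step 5
Reactants: 5 (4R)-4-hydroxy-3-methylcyclohex-2-en-1-one
Product: 6 (4R)-3-methyl-4-[(triethylsilyl)oxy]cyclohex-2-en-1-one
Conditions: Et3SiCl, imidazole, DMF, 0 °C
Reagents that add atoms: chlorotriethylsilane (CC[Si](Cl)(CC)CC)
Why: Standard silylation of the secondary alcohol; the silyl ether supplies steric bias in step 9 and is cleaved there by mild acid.

Step 6
Reactants: 6 (4R)-3-methyl-4-[(triethylsilyl)oxy]cyclohex-2-en-1-one
Product: 7 (4R)-2-iodo-3-methyl-4-[(triethylsilyl)oxy]cyclohex-2-en-1-one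
Conditions: I2, pyridine, CH2Cl2, rt
Reagents that add atoms: iodine (II)
Why: Pyridine-mediated α-iodination of an enone (conjugate addition of pyridine, iodination of the enolate, elimination).

Step 7
Reactants: 7 (4R)-2-iodo-3-methyl-4-[(triethylsilyl)oxy]cyclohex-2-en-1-one
Product: 8 2-(trimethylsilyl)ethyl (3R)-2-methyl-6-oxo-3-[(triethylsilyl)oxy]cyclohex-1-ene-1-carboxylate
Conditions: CO (1 atm), Me3SiCH2CH2OH, PdCl2(PPh3)2 (cat.), Et3N, DMF, 60 °C
Reagents that add atoms: carbon monoxide ([C-]#[O+]); 2-(trimethylsilyl)ethanol (C[Si](C)(C)CCO)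
Why: Palladium-catalysed alkoxycarbonylation of the vinyl iodide gives the alkylidene β-keto ester, which activates C2 as a radical acceptor and later directs the alkylation.

Step 8
Reactants: 9 5-bromo-2-methylpent-2-ene
Product: 10 (2R)-2-(2-bromoethyl)-3,3-dimethyloxirane
Conditions: D-fructose-derived Shi ketone (cat.), Oxone (KHSO5), K2CO3, Bu4NHSO4, MeCN–dimethoxymethane–aq. buffer, 0 °C
Reagents that add atoms: potassium peroxymonosulfate ([K+].[O-]S(=O)(=O)OO)
Why: Shi asymmetric epoxidation of the trisubstituted alkene through the spiro dioxirane transition state; the D-fructose-derived ketone should give the R epoxide.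

Step 9
Reactants: 8 2-(trimethylsilyl)ethyl (3R)-2-methyl-6-oxo-3-[(triethylsilyl)oxy]cyclohex-1-ene-1-carboxylate; 10 (2R)-2-(2-bromoethyl)-3,3-dimethyloxirane
Product: 12 2-(trimethylsilyl)ethyl (3R,5aR,9aR)-3-hydroxy-2,2,5a-trimethyl-7-oxodecahydro-1-benzoxepine-6-carboxylate, via Giese adduct 11 (not isolated)
Conditions: Bu3SnH (slow addition), AIBN (cat.), PhH, 80 °C; then 0 °C, (CF3)2CHOH, camphorsulfonic acid (cat.), 0 °C → rt
Reagents that add atoms: none
Why: The stannyl radical abstracts bromine from 10, and the primary radical adds to the β-carbon of the doubly activated alkene of 8 (Giese addition to an alkylidene β-keto ester); the stabilised radical is then reduced by Bu3SnH to 11. Addition should occur anti to the C3 silyloxy group, which allylic strain with the vinylic methyl holds pseudoaxial, and this sets the quaternary centre (5aR) trans to oxygen. On acidification the silyl ether oxygen opens the protonated epoxide at its tertiary carbon and loses silicon, a 7-endo-tet epoxide opening of the methyl-directed type known for oxepanes and pyrans, which closes the oxepane trans-fused. C3 comes unchanged from 10 (its C–O bond is never broken) and C9a from 8. The selectivity needed is endo over exo (oxepane over tetrahydropyran); it should be favoured by the cation-stabilising gem-dimethyl carbon, by neopentyl-type hindrance at the secondary epoxide carbon and by the ionising, weakly nucleophilic fluorinated alcohol. Both stages are known reaction types run in one flask.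

**Left-hand fragment**

Step 10
Reactants: 13 cyclopent-2-en-1-one; 14 1-methoxy-2-methyl-1-(trimethylsilyloxy)prop-1-ene; 15 tert-butyl 4-oxobutanoate
Product: 17 tert-butyl 4-hydroxy-4-[(2R)-2-(1-methoxy-2-methyl-1-oxopropan-2-yl)-5-oxocyclopentyl]butanoate, via silyl enol ether 16 (not isolated)
Conditions: chiral oxazaborolidinium triflimide (10 mol %), toluene, −20 °C; then 15, TiCl4, CH2Cl2, −78 °C; aq. NaHCO3
Reagents that add atoms: none
Why: Enantioselective Mukaiyama–Michael addition to the catalyst-activated enone sets the ring carbon bearing the quaternary group (R) and leaves a regiodefined silyl enol ether, which undergoes Mukaiyama aldol addition with 15 at the adjacent carbon.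

Step 11
Reactants: 17 tert-butyl 4-hydroxy-4-[(2R)-2-(1-methoxy-2-methyl-1-oxopropan-2-yl)-5-oxocyclopentyl]butanoate
Product: 18 tert-butyl 4-[(2R)-2-(1-methoxy-2-methyl-1-oxopropan-2-yl)-5-oxocyclopentylidene]butanoate
Conditions: MsCl, Et3N, CH2Cl2, −20 → 0 °C
Reagents that add atoms: none
Why: Mesylation and E1cB loss of methanesulfonate under a mild amine base should give the exocyclic enone without moving the double bond into the ring.

Step 12
Reactants: 18 tert-butyl 4-[(2R)-2-(1-methoxy-2-methyl-1-oxopropan-2-yl)-5-oxocyclopentylidene]butanoate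
Product: 19 tert-butyl 4-[(1R,2R)-2-(1-methoxy-2-methyl-1-oxopropan-2-yl)-5-oxocyclopentyl]butanoate
Conditions: H2 (1 atm), Pd/C, EtOAc, rt
Reagents that add atoms: none
Why: Heterogeneous hydrogenation delivers hydrogen to the alkylidene carbon from the face opposite the bulky quaternary substituent, so the two side chains end up cis (kinetic product, used at once).

Step 13
Reactants: 19 tert-butyl 4-[(1R,2R)-2-(1-methoxy-2-methyl-1-oxopropan-2-yl)-5-oxocyclopentyl]butanoate
Product: 20 tert-butyl 4-[(1R,2R)-2-(1-methoxy-2-methyl-1-oxopropan-2-yl)-5-methylidenecyclopentyl]butanoate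
Conditions: Zn, CH2Br2, TiCl4, THF–CH2Cl2, 0 °C → rt
Reagents that add atoms: dibromomethane (BrCBr)
Why: Takai–Lombardo methylenation is non-basic, so the epimerisable cis centre next to the ketone and both esters should survive.

Step 14
Reactants: 20 tert-butyl 4-[(1R,2R)-2-(1-methoxy-2-methyl-1-oxopropan-2-yl)-5-methylidenecyclopentyl]butanoate
Product: 21 tert-butyl (3aR,8aR)-4,4-dimethyl-1-methylidene-5-oxodecahydroazulene-6-carboxylate
Conditions: LiN(SiMe3)2, THF, −78 → 0 °C (high dilution); aq. NH4Cl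
Reagents that add atoms: none
Why: Dieckmann condensation; the tert-butyl ester enolate (the only enolisable ester) acylates the neopentyl methyl ester and closes the seven-membered ring as a cis-fused bicycle, driven by deprotonation of the β-keto ester.

Step 15
Reactants: 21 tert-butyl (3aR,8aR)-4,4-dimethyl-1-methylidene-5-oxodecahydroazulene-6-carboxylate
Product: 22 (3aR,8aR)-4,4-dimethyl-1-methylideneoctahydroazulen-5(1H)-one
Conditions: DMSO–H2O, 150 °C
Reagents that add atoms: none
Why: Thermal dealkoxycarbonylation of a tert-butyl β-keto ester (loss of isobutene, then decarboxylation) under neutral conditions that spare the exocyclic alkene.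

Step 16
Reactants: 22 (3aR,8aR)-4,4-dimethyl-1-methylideneoctahydroazulen-5(1H)-one
Product: 23 (3aR,6R,8aR)-4,4,6-trimethyl-1-methylideneoctahydroazulen-5(1H)-one
Conditions: LiN(iPr)2, THF, −78 °C; MeI
Reagents that add atoms: iodomethane (CI)
Why: Only C6 can be enolised; kinetic methylation from the convex face of the cis-fused bicycle should place the methyl group cis to the ring-fusion hydrogens (6R).

Step 17
Reactants: 23 (3aR,6R,8aR)-4,4,6-trimethyl-1-methylideneoctahydroazulen-5(1H)-one
Product: 24 (1R,3aR,6R,8aR)-1-hydroxy-1,4,4,6-tetramethyloctahydroazulen-5(1H)-one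
Conditions: Mn(dpm)3 (dpm = dipivaloylmethanate, cat.), PhSiH3, O2 (1 atm), iPrOH–CH2Cl2, 0 °C
Reagents that add atoms: dioxygen (O=O)
Why: Mukaiyama hydration; hydrogen-atom transfer to the 1,1-disubstituted alkene gives the tertiary radical, which O2 should trap on the convex face (Markovnikov alcohol, 1R, hydroxyl cis to the ring-fusion hydrogens).

Step 18
Reactants: 24 (1R,3aR,6R,8aR)-1-hydroxy-1,4,4,6-tetramethyloctahydroazulen-5(1H)-one
Product: 25 (1R,3aR,6R,8aR)-5-ethenyl-1,4,4,6-tetramethyldecahydroazulene-1,5-diol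
Conditions: CH2=CHMgBr, CeCl3, THF, −78 → 0 °C; aq. NH4Cl
Reagents that add atoms: vinylmagnesium bromide (C=C[Mg]Br)
Why: The organocerium reagent adds to the hindered, enolisable ketone without epimerising C6; the new carbinol centre is lost in step 19.

**Union and completion**

Step 19
Reactants: 12 2-(trimethylsilyl)ethyl (3R,5aR,9aR)-3-hydroxy-2,2,5a-trimethyl-7-oxodecahydro-1-benzoxepine-6-carboxylate; 25 (1R,3aR,6R,8aR)-5-ethenyl-1,4,4,6-tetramethyldecahydroazulene-1,5-diol
Product: 26 2-(trimethylsilyl)ethyl (3R,5aR,9aR)-3-hydroxy-6-{(2E)-2-[(1R,3aR,6R,8aR)-1-hydroxy-1,4,4,6-tetramethyloctahydroazulen-5(1H)-ylidene]ethyl}-2,2,5a-trimethyl-7-oxodecahydro-1-benzoxepine-6-carboxylate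
Conditions: Pd(PPh3)4 (cat.), Et3B, THF, 50 °C
Reagents that add atoms: none
Why: Et3B-promoted Tsuji–Trost allylation with a free tertiary allylic alcohol; zerovalent palladium ionises it to a π-allyl complex that the β-keto ester enolate attacks at the unsubstituted terminus, and the bulkier CMe2 ring carbon takes the syn position, so the E trisubstituted alkene should result.

Step 20
Reactants: 26 the coupled β-keto ester
Product: 27 (3R,5aR,6R,9aR)-3-hydroxy-6-{(2E)-2-[(1R,3aR,6R,8aR)-1-hydroxy-1,4,4,6-tetramethyloctahydroazulen-5(1H)-ylidene]ethyl}-2,2,5a-trimethyloctahydro-1-benzoxepin-7(2H)-one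
Conditions: Bu4NF, THF, 0 → 50 °C; aq. NH4Cl
Reagents that add atoms: none
Why: Fluoride cleaves the 2-(trimethylsilyl)ethyl ester and the β-keto acid decarboxylates; protonation and equilibration of the ketone should place the side chain equatorial (6R), cis to the axial angular methyl.

Step 21
Reactants: 27 the bicyclic ketone
Product: 28 (3R,5aR,6R,7S,9aR)-6-{(2E)-2-[(1R,3aR,6R,8aR)-1-hydroxy-1,4,4,6-tetramethyloctahydroazulen-5(1H)-ylidene]ethyl}-2,2,5a,7-tetramethyldecahydro-1-benzoxepine-3,7-diol (CNP0167890.2)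
Conditions: MeMgBr, CeCl3, THF, −78 → 0 °C
Reagents that add atoms: methylmagnesium bromide (C[Mg]Br)
Why: The methylcerium reagent should attack the ketone equatorially, because the axial angular methyl at C5a blocks axial approach, giving the axial tertiary alcohol (7S) of the target.

**Compound list**

1 | 4-methoxy-2-methylphenol | COc1ccc(O)c(C)c1 | starting material
2 | 4,4-dimethoxy-2-methylcyclohexa-2,5-dien-1-one | COC1(OC)C=CC(=O)C(C)=C1 | intermediate
3 | 4,4-dimethoxy-2-methylcyclohex-2-en-1-one | COC1(OC)CCC(=O)C(C)=C1 | intermediate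
4 | (1R)-4,4-dimethoxy-2-methylcyclohex-2-en-1-ol | COC1(OC)CC[C@@H](O)C(C)=C1 | intermediate
5 | (4R)-4-hydroxy-3-methylcyclohex-2-en-1-one | O=C1CC[C@@H](O)C(C)=C1 | intermediate
6 | (4R)-3-methyl-4-[(triethylsilyl)oxy]cyclohex-2-en-1-one | O=C1CC[C@@H](O[Si](CC)(CC)CC)C(C)=C1 | intermediate
7 | (4R)-2-iodo-3-methyl-4-[(triethylsilyl)oxy]cyclohex-2-en-1-one | O=C1CC[C@@H](O[Si](CC)(CC)CC)C(C)=C1I | intermediate
8 | 2-(trimethylsilyl)ethyl (3R)-2-methyl-6-oxo-3-[(triethylsilyl)oxy]cyclohex-1-ene-1-carboxylate | O=C1CC[C@@H](O[Si](CC)(CC)CC)C(C)=C1C(=O)OCC[Si](C)(C)C | intermediate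
9 | 5-bromo-2-methylpent-2-ene | CC(C)=CCCBr | starting material
10 | (2R)-2-(2-bromoethyl)-3,3-dimethyloxirane | BrCC[C@H]1OC1(C)C | intermediate
11 | 2-(trimethylsilyl)ethyl (2R,3R)-2-{2-[(2R)-3,3-dimethyloxiran-2-yl]ethyl}-2-methyl-6-oxo-3-[(triethylsilyl)oxy]cyclohexane-1-carboxylate | O=C1CC[C@@H](O[Si](CC)(CC)CC)[C@](C)(CC[C@H]2OC2(C)C)C1C(=O)OCC[Si](C)(C)C | intermediate
12 | 2-(trimethylsilyl)ethyl (3R,5aR,9aR)-3-hydroxy-2,2,5a-trimethyl-7-oxodecahydro-1-benzoxepine-6-carboxylate | O=C1CC[C@H]2OC(C)(C)[C@H](O)CC[C@]2(C)C1C(=O)OCC[Si](C)(C)C | intermediate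
13 | cyclopent-2-en-1-one | O=C1C=CCC1 | starting material
14 | 1-methoxy-2-methyl-1-(trimethylsilyloxy)prop-1-ene | COC(O[Si](C)(C)C)=C(C)C | starting material
15 | tert-butyl 4-oxobutanoate | CC(C)(C)OC(=O)CCC=O | starting material
16 | methyl 2-methyl-2-{(1R)-3-[(trimethylsilyl)oxy]cyclopent-2-en-1-yl}propanoate | COC(=O)C(C)(C)[C@@H]1CCC(O[Si](C)(C)C)=C1 | intermediate
17 | tert-butyl 4-hydroxy-4-[(2R)-2-(1-methoxy-2-methyl-1-oxopropan-2-yl)-5-oxocyclopentyl]butanoate | CC(C)(C)OC(=O)CCC(O)C1C(=O)CC[C@H]1C(C)(C)C(=O)OC | intermediate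
18 | tert-butyl 4-[(2R)-2-(1-methoxy-2-methyl-1-oxopropan-2-yl)-5-oxocyclopentylidene]butanoate | CC(C)(C)OC(=O)CCC=C1C(=O)CC[C@H]1C(C)(C)C(=O)OC | intermediate
19 | tert-butyl 4-[(1R,2R)-2-(1-methoxy-2-methyl-1-oxopropan-2-yl)-5-oxocyclopentyl]butanoate | CC(C)(C)OC(=O)CCC[C@H]1C(=O)CC[C@H]1C(C)(C)C(=O)OC | intermediate
20 | tert-butyl 4-[(1R,2R)-2-(1-methoxy-2-methyl-1-oxopropan-2-yl)-5-methylidenecyclopentyl]butanoate | CC(C)(C)OC(=O)CCC[C@H]1C(=C)CC[C@H]1C(C)(C)C(=O)OC | intermediate
21 | tert-butyl (3aR,8aR)-4,4-dimethyl-1-methylidene-5-oxodecahydroazulene-6-carboxylate | CC(C)(C)OC(=O)C1CC[C@@H]2[C@@H](CCC2=C)C(C)(C)C1=O | intermediate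
22 | (3aR,8aR)-4,4-dimethyl-1-methylideneoctahydroazulen-5(1H)-one | C1CC[C@@H]2[C@@H](CCC2=C)C(C)(C)C1=O | intermediate
23 | (3aR,6R,8aR)-4,4,6-trimethyl-1-methylideneoctahydroazulen-5(1H)-one | C[C@@H]1CC[C@@H]2[C@@H](CCC2=C)C(C)(C)C1=O | intermediate
24 | (1R,3aR,6R,8aR)-1-hydroxy-1,4,4,6-tetramethyloctahydroazulen-5(1H)-one | C[C@@H]1CC[C@@H]2[C@@H](CC[C@@]2(C)O)C(C)(C)C1=O | intermediate
25 | (1R,3aR,6R,8aR)-5-ethenyl-1,4,4,6-tetramethyldecahydroazulene-1,5-diol | C[C@@H]1CC[C@@H]2[C@@H](CC[C@@]2(C)O)C(C)(C)C1(O)C=C | intermediate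
26 | 2-(trimethylsilyl)ethyl (3R,5aR,9aR)-3-hydroxy-6-{(2E)-2-[(1R,3aR,6R,8aR)-1-hydroxy-1,4,4,6-tetramethyloctahydroazulen-5(1H)-ylidene]ethyl}-2,2,5a-trimethyl-7-oxodecahydro-1-benzoxepine-6-carboxylate | C[C@@H]1CC[C@@H]2[C@@H](CC[C@@]2(C)O)C(C)(C)/C1=C/CC1(C(=O)OCC[Si](C)(C)C)[C@@]2(C)CC[C@@H](O)C(C)(C)O[C@@H]2CCC1=O | intermediate
27 | (3R,5aR,6R,9aR)-3-hydroxy-6-{(2E)-2-[(1R,3aR,6R,8aR)-1-hydroxy-1,4,4,6-tetramethyloctahydroazulen-5(1H)-ylidene]ethyl}-2,2,5a-trimethyloctahydro-1-benzoxepin-7(2H)-one | C[C@@H]1CC[C@@H]2[C@@H](CC[C@@]2(C)O)C(C)(C)/C1=C/C[C@@H]1[C@@]2(C)CC[C@@H](O)C(C)(C)O[C@@H]2CCC1=O | intermediate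
28 | (3R,5aR,6R,7S,9aR)-6-{(2E)-2-[(1R,3aR,6R,8aR)-1-hydroxy-1,4,4,6-tetramethyloctahydroazulen-5(1H)-ylidene]ethyl}-2,2,5a,7-tetramethyldecahydro-1-benzoxepine-3,7-diol | C[C@@H]1CC[C@@H]2[C@@H](CC[C@@]2(C)O)C(C)(C)/C1=C/C[C@@H]1[C@@]2(C)CC[C@@H](O)C(C)(C)O[C@@H]2CC[C@]1(C)O | target

**Step count.** Total: 21 steps. Longest linear sequence: 12 steps (13 → 28 through steps 10–21).

**Steps most likely to fail**

Step 9. The primary radical may be reduced before it adds to the hindered tetrasubstituted acceptor, and in the acid stage exo closure to a tetrahydropyran or rearrangement of the epoxide may compete with the endo mode. Fallback: the two bonds are made separately by known reactions. From 8, CuBr·SMe2-catalysed conjugate addition of (4-methylpent-3-en-1-yl)magnesium bromide in the presence of Me3SiCl, followed by mild acidic work-up, should give 2-(trimethylsilyl)ethyl (2R,3R)-2-methyl-2-(4-methylpent-3-en-1-yl)-6-oxo-3-[(triethylsilyl)oxy]cyclohexane-1-carboxylate F1. Shi epoxidation of the side-chain alkene (stoichiometric ketone at pH 8, to spare the β-keto ester) then gives 11, now isolated. Treatment of 11 with BF3·OEt2 in CH2Cl2 at −78 °C, with the silyl ether as the nucleophile, returns to the route at 12.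

Step 19. Ionisation of the doubly neopentyl tertiary allylic alcohol may be slow and the congested enolate (a quaternary carbon is formed next to a quaternary carbon) may attack sluggishly, so that elimination of the π-allyl complex to a diene or O-allylation takes over. Fallback: from 25, 1,3-transposition of the hydroxyl group with Ph3SiOReO3 (cat.) should give (2E)-2-[(1R,3aR,6R,8aR)-1-hydroxy-1,4,4,6-tetramethyloctahydroazulen-5(1H)-ylidene]ethan-1-ol F2. Appel bromination (CBr4, PPh3; the tertiary alcohol is inert) converts it into (1R,3aR,5E,6R,8aR)-5-(2-bromoethylidene)-1,4,4,6-tetramethyldecahydroazulen-1-ol F3. C-alkylation of 12 with F3 (Cs2CO3, DMF) returns to the route at 26.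

Step 14. Acylation at the neopentyl methyl ester may be too slow, so that intermolecular Claisen condensation of the tert-butyl ester wins. Fallback: an aldol closure on a more electrophilic carbonyl. From 20, LiBH4 should reduce the methyl ester selectively to tert-butyl 4-[(1R,2R)-2-(1-hydroxy-2-methylpropan-2-yl)-5-methylidenecyclopentyl]butanoate F4. Dess–Martin oxidation gives the non-enolisable aldehyde tert-butyl 4-[(1R,2R)-2-(2-methyl-1-oxopropan-2-yl)-5-methylidenecyclopentyl]butanoate F5. LiN(iPr)2 then effects intramolecular aldol addition of the ester enolate to give tert-butyl (3aR,8aR)-5-hydroxy-4,4-dimethyl-1-methylidenedecahydroazulene-6-carboxylate F6. A second Dess–Martin oxidation returns to the route at 21.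

Further compounds
F1 | step 9 | 2-(trimethylsilyl)ethyl (2R,3R)-2-methyl-2-(4-methylpent-3-en-1-yl)-6-oxo-3-[(triethylsilyl)oxy]cyclohexane-1-carboxylate | O=C1CC[C@@H](O[Si](CC)(CC)CC)[C@](C)(CCC=C(C)C)C1C(=O)OCC[Si](C)(C)C
F2 | step 19 | (2E)-2-[(1R,3aR,6R,8aR)-1-hydroxy-1,4,4,6-tetramethyloctahydroazulen-5(1H)-ylidene]ethan-1-ol | C[C@@H]1CC[C@@H]2[C@@H](CC[C@@]2(C)O)C(C)(C)/C1=C/CO
F3 | step 19 | (1R,3aR,5E,6R,8aR)-5-(2-bromoethylidene)-1,4,4,6-tetramethyldecahydroazulen-1-ol | C[C@@H]1CC[C@@H]2[C@@H](CC[C@@]2(C)O)C(C)(C)/C1=C/CBr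
F4 | step 14 | tert-butyl 4-[(1R,2R)-2-(1-hydroxy-2-methylpropan-2-yl)-5-methylidenecyclopentyl]butanoate | CC(C)(C)OC(=O)CCC[C@H]1C(=C)CC[C@H]1C(C)(C)CO
F5 | step 14 | tert-butyl 4-[(1R,2R)-2-(2-methyl-1-oxopropan-2-yl)-5-methylidenecyclopentyl]butanoate | CC(C)(C)OC(=O)CCC[C@H]1C(=C)CC[C@H]1C(C)(C)C=O
F6 | step 14 | tert-butyl (3aR,8aR)-5-hydroxy-4,4-dimethyl-1-methylidenedecahydroazulene-6-carboxylate | CC(C)(C)OC(=O)C1CC[C@@H]2[C@@H](CCC2=C)C(C)(C)C1O
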